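**Reading late.** Read the flask at 12 d, the end of the window, and the question is whether EjEjEbEj has already passed its top.

| flask | Dx | Xa | remark | time |
|---|---|---|---|---|
| red | 0.0095 M | 0.76 mM (held) | run made earlier |  |
| ochre | 0.038 M | 0.76 mM (held) | run made earlier |  |
| flask | 0.019 M | 0.76 mM (held) |  | 12 d |

| run | time / d | EjEjEbEj / % | Dx / % |
|---|---|---|---|
| red | 1.25 | 25.5 | 0.3 |
| red | 2.50 | 66.7 | 0 |
| red | 4.00 | 78.4 | 0.3 |
| red | 8.00 | 57.5 | 0 |
| red | 15.0 | 31.2 | 0.1 |
| ochre | 1.25 | 5.6 | 66.8 |
| ochre | 2.50 | 21.7 | 46.2 |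
| ochre | 4.00 | 41.9 | 22.1 |
| ochre | 8.00 | 71.0 | 0.2 |
| ochre | 15.0 | 39.0 | 0 |

(each reading ± 0.5 percentage points)

1. time up to 12 d at which EjEjEbEj stands highest
2. the amount of EjEjEbEj, in percent of the Dx charged, at that time

- given per volume of solution although it is solid: Dx
- at the start none of Dx is in solution
- at the start none of Xa is in solution

**The tail.** In the red run EjEjEbEj falls from 57.5 % at 8.00 d to 31.2 % at 15.0 d. Taken as a steady fractional fall (pseudo-first-order in form), that reads 0.0873 /d. Trace a tail back at that rate to the whole charge and it lands at 1.66 d in red and 4.22 d in ochre. The flask's charge lies a third of the way from red's charge to ochre's, so I give it 2.52 d. This landing time is the tail lag.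

**Turned round.** With that lag, the flask's tail stands at 43.7 % of the charge at 12 d. For the top to sit at the window's end, this figure would have to reach the top itself. Going a third of the way between the highest readings, 78.4 % at 4.00 d and 71.0 % at 8.00 d, I put that top at 75.9 % near 5.33 d. The lag would then have to be 8.84 d, not 2.52 d, so I expect the top before the window's end.

**The flask.** The forecast, earlier and higher than my figures, put the top at 4.8 d and 77 %, “safely inside the 12 d window”. The flask gives 4.86 d and 76.9 %.

    Ej + EbEj → EjEbEj (k = 0.0280 /M/s)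
    Ej + EjEjEbEj → Ek (k = 0.00140 /M/s)
    Ej + EjEbEj → EjEjEbEj (k = 0.0380 /M/s)
    Dx ⇌ Eb, rate k4*(cs4 - [Eb]) while solid is left; crystals form when [Eb] > cs4 (solubility = 5.50 mM, k = 2.40 × 10⁻⁴ /s)
    Eb + Ej → EbEj (k = 0.0200 /M/s)
    Xa ⇌ Ej, rate k6*(csat - [Ej]) (kL = 0.00260 /s)

**Next flask over.** At 12.0 d the flask holds 43.5 % of its charge as EjEjEbEj, where the tail lag gave 43.7 %, and 56.5 % as Ek. Now take a neighbour flask charged with 0.011 M of Dx, with the time and the other settings held. Placed the same way between red and ochre, its lag comes to 1.80 d, and its tail at 12 d to 41.0 %. That neighbour tops out at 78.4 %, and at 12.0 d it holds 40.8 % as EjEjEbEj and 59.2 % as Ek.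

The runs were generated by integration with made-up constants; scatter was added.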